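**Plan**
- Retrosynthesis: the two C–Br bonds of ring B (C3', C5') are cut first, then the ring B bonds C2'–C3' and C4'–C5' in a [4+2] sense, then the silyl enol ether, the exocyclic methylene (olefination) and the alkyl C–O bond to the ring A oxygen.
- Enabling feature: in ring B, C1' (ether oxygen) and C6' (hydroxyl) are neighbouring oxygenated carbons. Without the bromines, C2'=C1'–C6'=C5' is a 2,3-dioxygenated butadiene and C3'–C4' is a two-carbon acetylene equivalent.
- Forward: ring A is bought complete as phenol 1. Its oxygen is joined to a C3 ketophosphonate, which is methylenated and silylated to the diene. Ring B is then closed by Diels–Alder reaction and double sulfinate loss, and desilylation and dibromination finish the route.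
- Stereochemistry: the target is achiral. The trans sulfonyl stereocentres of the cycloadduct are transient and disappear on aromatisation.

Key step: step 4

Assumption: ring B is numbered with C1' on the diaryl ether oxygen and C6' on the hydroxyl (bromines at C3', C5'); phenol 1 and diazophosphonate 2 are taken as purchasable.

**Step 1**
Reactants: 1 2,4-dibromo-6-methoxyphenol; 2 dimethyl (1-diazo-2-oxopropyl)phosphonate
Product: 3 dimethyl [1-(2,4-dibromo-6-methoxyphenoxy)-2-oxopropyl]phosphonate (racemic)
Conditions: Rh2(OAc)4 (2 mol %), PhMe, 80 °C, slow addition of 2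
Reagents that add atoms: none
Why: Rh2(OAc)4 turns the diazo ketophosphonate into an electrophilic carbenoid that the phenol oxygen captures (oxonium ylide, then proton shift), a carbenoid O–H insertion that etherifies the hindered 2,6-disubstituted phenol without an SN2 step or a strong base.

**Step 2**
Reactants: 3 dimethyl [1-(2,4-dibromo-6-methoxyphenoxy)-2-oxopropyl]phosphonate; 4 formaldehyde (37% aqueous)
Product: 5 3-(2,4-dibromo-6-methoxyphenoxy)but-3-en-2-one
Conditions: aq. CH2O (3 equiv), K2CO3 (1.5 equiv), THF–H2O, 0 °C to rt
Reagents that add atoms: none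
Why: the phosphonate carbanion, formed at the only acidic C–H, adds to formaldehyde and collapses by the Horner–Wadsworth–Emmons pathway, so the methylene can only end up on the aryloxy-bearing carbon.

**Step 3**
Reactants: 5 3-(2,4-dibromo-6-methoxyphenoxy)but-3-en-2-one
Product: 6 tert-butyl{[3-(2,4-dibromo-6-methoxyphenoxy)buta-1,3-dien-2-yl]oxy}dimethylsilane
Conditions: TBSOTf (1.2 equiv), Et3N (2 equiv), CH2Cl2, 0 °C; cold NaHCO3 wash, quick filtration through Et3N-deactivated silica, used at once
Reagents that add atoms: tert-butyldimethylsilyl trifluoromethanesulfonate, CC(C)(C)[Si](C)(C)OS(=O)(=O)C(F)(F)F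
Why: soft enolisation of the methyl ketone (its only enolisable side) by silyl triflate and amine is the standard silyl enol ether formation that converts vinyl ketones into 2-silyloxybutadienes, and it avoids amide bases that could metalate the ring A C–H between the two bromines.

**Step 4**
Reactants: 6 tert-butyl{[3-(2,4-dibromo-6-methoxyphenoxy)buta-1,3-dien-2-yl]oxy}dimethylsilane; 7 (E)-1,2-bis(phenylsulfonyl)ethene
Product: 11 tert-butyl[2-(2,4-dibromo-6-methoxyphenoxy)phenoxy]dimethylsilane, via bis-sulfone cycloadduct 8 (not isolated), via vinyl sulfone diene 9 (not isolated), via allyl sulfone diene 10 (not isolated)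
Conditions: 7 (1.05 equiv), PhMe, 100 °C; then DBU (3 equiv), 70 °C, same pot
Reagents that add atoms: none
Why: The electron-rich 2-aryloxy-3-silyloxydiene 6 and the doubly sulfonyl-activated alkene 7 should combine in a concerted, suprafacial, normal-demand [4π+2π] cycloaddition (intermolecular Diels–Alder reaction) that closes ring B by forming C2'–C3' and C4'–C5' in one event and leaves the C1'=C6' enol ether double bond in place. The closest known chemistry is the Diels–Alder reactivity of 2,3-bis(silyloxy)butadienes and the use of 1,2-bis(phenylsulfonyl)ethene as an acetylene equivalent whose adducts lose benzenesulfinic acid to amine bases. DBU removes an α-sulfonyl proton of 8 and expels the neighbouring sulfinate (E1cB) to give 9, a γ-deprotonation and α-reprotonation shift the double bond to give allyl sulfone 10, and a second β-elimination leaves the benzene ring, so no oxidant is required. The two sulfonyl-bearing carbons of 8 are trans because addition to the E alkene is suprafacial, but both stereocentres are erased on aromatisation and no stereocontrol is needed. Regiochemistry does not arise because the dienophile is symmetrical and either order of sulfinate loss leads to the same arene; loss of sulfinate rather than aryloxide or silanolate is favoured because both oxygen substituents remain on sp2 carbons along this pathway and the sulfonyl-activated protons are the most acidic.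

**Step 5**
Reactants: 11 tert-butyl[2-(2,4-dibromo-6-methoxyphenoxy)phenoxy]dimethylsilane
Product: 12 2-(2,4-dibromo-6-methoxyphenoxy)phenol
Conditions: TBAF (1.1 equiv), AcOH (1.1 equiv), THF, 0 °C
Reagents that add atoms: none
Why: fluoride-mediated desilylation of the aryl silyl ether, buffered by acetic acid as proton source, should free the phenol without touching the diaryl ether or the aryl bromides.

**Step 6**
Reactants: 12 2-(2,4-dibromo-6-methoxyphenoxy)phenol
Product: 13 2,4-dibromo-6-(2,4-dibromo-6-methoxyphenoxy)phenol (CNP0236935.0)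
Conditions: Br2 (2.05 equiv), CH2Cl2, 0 °C to rt
Reagents that add atoms: bromine, BrBr
Why: electrophilic aromatic bromination is steered by the free hydroxyl of ring B to its only open para (C3') and ortho (C5') carbons, while ring A, deactivated by two bromines and with both open positions flanked by substituents, and the weaker aryloxy donor are not expected to compete.

**Compound list**
1 | 2,4-dibromo-6-methoxyphenol | COc1cc(Br)cc(Br)c1O | starting material
2 | dimethyl (1-diazo-2-oxopropyl)phosphonate | CC(=O)C(=[N+]=[N-])P(=O)(OC)OC | starting material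
3 | dimethyl [1-(2,4-dibromo-6-methoxyphenoxy)-2-oxopropyl]phosphonate (racemic) | COc1cc(Br)cc(Br)c1OC(C(C)=O)P(=O)(OC)OC | intermediate
4 | formaldehyde (37% aqueous solution) | C=O | starting material
5 | 3-(2,4-dibromo-6-methoxyphenoxy)but-3-en-2-one | COc1cc(Br)cc(Br)c1OC(=C)C(C)=O | intermediate
6 | tert-butyl{[3-(2,4-dibromo-6-methoxyphenoxy)buta-1,3-dien-2-yl]oxy}dimethylsilane | C=C(Oc1c(OC)cc(Br)cc1Br)C(=C)O[Si](C)(C)C(C)(C)C | intermediate
7 | (E)-1,2-bis(phenylsulfonyl)ethene | O=S(=O)(/C=C/S(=O)(=O)c1ccccc1)c1ccccc1 | starting material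
8 | tert-butyl{[(4R*,5R*)-2-(2,4-dibromo-6-methoxyphenoxy)-4,5-bis(phenylsulfonyl)cyclohex-1-en-1-yl]oxy}dimethylsilane (trans, racemic, one enantiomer drawn) | COc1cc(Br)cc(Br)c1OC1=C(O[Si](C)(C)C(C)(C)C)C[C@@H](S(=O)(=O)c2ccccc2)[C@H](S(=O)(=O)c2ccccc2)C1 | intermediate
9 | tert-butyl{[2-(2,4-dibromo-6-methoxyphenoxy)-5-(phenylsulfonyl)cyclohexa-1,4-dien-1-yl]oxy}dimethylsilane (the regioisomer with the sulfone on the aryloxy side converges) | COc1cc(Br)cc(Br)c1OC1=C(O[Si](C)(C)C(C)(C)C)CC(S(=O)(=O)c2ccccc2)=CC1 | intermediate
10 | tert-butyl{[2-(2,4-dibromo-6-methoxyphenoxy)-5-(phenylsulfonyl)cyclohexa-1,3-dien-1-yl]oxy}dimethylsilane (racemic) | COc1cc(Br)cc(Br)c1OC1=C(O[Si](C)(C)C(C)(C)C)CC(S(=O)(=O)c2ccccc2)C=C1 | intermediate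
11 | tert-butyl[2-(2,4-dibromo-6-methoxyphenoxy)phenoxy]dimethylsilane | COc1cc(Br)cc(Br)c1Oc1ccccc1O[Si](C)(C)C(C)(C)C | intermediate
12 | 2-(2,4-dibromo-6-methoxyphenoxy)phenol | COc1cc(Br)cc(Br)c1Oc1ccccc1O | intermediate
13 | 2,4-dibromo-6-(2,4-dibromo-6-methoxyphenoxy)phenol | COc1cc(Br)cc(Br)c1Oc1cc(Br)cc(Br)c1O | target

**Totals**
Total steps: 6. Longest linear sequence: 6 steps (1 to 13).

**Steps most likely to fail**

Step 4 (key step). The diene, twisted by its two bulky oxygen substituents, may cycloadd so slowly that it hydrolyses or oligomerises first. The base cascade may also stall after the first sulfinate loss, or drift through an unwanted proton shift into loss of aryloxide. The fallback sets out from 6 and returns at 11. Diene 6 would be heated with phenyl vinyl sulfoxide (C=CS(=O)c1ccccc1) and solid NaHCO3 in toluene at 110 °C. The Diels–Alder adduct tert-butyl{[2-(2,4-dibromo-6-methoxyphenoxy)-5-(phenylsulfinyl)cyclohex-1-en-1-yl]oxy}dimethylsilane F1 (regio- and stereoisomer mixture, not isolated) should lose benzenesulfenic acid by base-free thermal syn-elimination. This gives tert-butyl{[2-(2,4-dibromo-6-methoxyphenoxy)cyclohexa-1,4-dien-1-yl]oxy}dimethylsilane F2; a conjugated diene isomer would converge. Dehydrogenation of F2 with DDQ in benzene at room temperature then gives 11.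

Step 1. The acceptor-substituted carbenoid may be consumed by dimerisation, Wolff rearrangement or ylide formation at the methoxy oxygen or the ortho bromine before the hindered, weakly nucleophilic hydroxyl traps it. The fallback sets out from 1 and returns at 5, bypassing step 2 as well. Phenol 1 would be O-alkylated with 3-chlorobutan-2-one (CC(Cl)C(C)=O; K2CO3, catalytic KI, acetone, reflux) to 3-(2,4-dibromo-6-methoxyphenoxy)butan-2-one F3. PhSeCl in EtOAc at room temperature should selenenylate the more substituted, oxygen-stabilised enol to give 3-(2,4-dibromo-6-methoxyphenoxy)-3-(phenylselanyl)butan-2-one F4. Oxidation with H2O2 and pyridine in CH2Cl2 at 0 °C would give 3-(2,4-dibromo-6-methoxyphenoxy)-3-(phenylseleninyl)butan-2-one F5 (not isolated). Its syn-elimination can only run toward the C4 methyl group and delivers enone 5.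

Step 6. Over-bromination of ring B may occur, or the second bromine may enter para to the aryloxy oxygen (C4') rather than ortho to the hydroxyl. The fallback sets out from 12 and returns at 13 in two reagent-controlled stages. Tetrabutylammonium tribromide (1 equiv, CH2Cl2–MeOH, rt) should brominate only para to the hydroxyl, giving 4-bromo-2-(2,4-dibromo-6-methoxyphenoxy)phenol F6. NBS (1 equiv) with catalytic i-Pr2NH in CH2Cl2 at 0 °C would then deliver bromine ortho to the hydroxyl through the hydrogen-bonded N-bromoamine, giving 13.

**Further compounds**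
F1 | step 4 | tert-butyl{[2-(2,4-dibromo-6-methoxyphenoxy)-5-(phenylsulfinyl)cyclohex-1-en-1-yl]oxy}dimethylsilane (isomer mixture, one regioisomer drawn) | COc1cc(Br)cc(Br)c1OC1=C(O[Si](C)(C)C(C)(C)C)CC(S(=O)c2ccccc2)CC1
F2 | step 4 | tert-butyl{[2-(2,4-dibromo-6-methoxyphenoxy)cyclohexa-1,4-dien-1-yl]oxy}dimethylsilane | COc1cc(Br)cc(Br)c1OC1=C(O[Si](C)(C)C(C)(C)C)CC=CC1
F3 | step 1 | 3-(2,4-dibromo-6-methoxyphenoxy)butan-2-one (racemic) | COc1cc(Br)cc(Br)c1OC(C)C(C)=O
F4 | step 1 | 3-(2,4-dibromo-6-methoxyphenoxy)-3-(phenylselanyl)butan-2-one (racemic) | COc1cc(Br)cc(Br)c1OC(C)([Se]c2ccccc2)C(C)=O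
F5 | step 1 | 3-(2,4-dibromo-6-methoxyphenoxy)-3-(phenylseleninyl)butan-2-one (diastereomer mixture) | COc1cc(Br)cc(Br)c1OC(C)([Se](=O)c2ccccc2)C(C)=O
F6 | step 6 | 4-bromo-2-(2,4-dibromo-6-methoxyphenoxy)phenol | COc1cc(Br)cc(Br)c1Oc1cc(Br)ccc1O
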